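The runs were computed from invented constants; scatter was added.

5 questions stand on this flask, and I answer the first two by one quantity.

| flask | solid substrate | remark | time |
|---|---|---|---|
| dusk | 2.1 M | run made earlier |  |
| flask | 1.5 M |  | 40 min |

dusk run (percent of the solid substrate charged)

| time / min | solid substrate / % | target / % | side product B / % |
|---|---|---|---|
| 4.00 | 100 | 0 | 0 |
| 10.0 | 92 | 0 | 3 |
| 20.0 | 85 | 2 | 4 |
| 30.0 | 76 | 3 | 11 |
| 40.0 | 70 | 2 | 12 |

(standard deviation of a reading: 1.5 percentage points)

- given per volume of solution although it is solid: solid substrate
- at the start none of the solid substrate is in solution
- what has only dissolved of solid substrate counts as not reacted
- the reaction counts as stopped when no species that holds the solid substrate changes by six tenths of a point or more over the second half of the time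

- which holds at 40 min: what has brought the reaction to rest, or that it has not come to rest (for what has run out or reacted, a solid counts together with what of it has only dissolved) (it is still moving / forward and back rates have come level / all of the solid substrate has reacted)
- part of the solid substrate that has turned into other species by 40 min (what has only dissolved does not count)
- how much target there is at 40 min, in percent of the solid substrate charged
- how much side product B there is at 40 min, in percent of the solid substrate charged
- how much intermediate C there is at 40 min, in percent of the solid substrate charged

1. The dusk run loses 15 percentage points of its solid substrate from the full charge to 20.0 min, and 15 points in the next 20.0 min. Yet the later stretch starts with less solid than the earlier one. In the dusk run, a loss in proportion to what stands gives 12.8% of the charge there.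

2. I read this as a zero-order loss. So I replace the curve by its mean, the supply rate 0.0157 M/min: the fraction lost, times the charge, per minute.

3. The two dusk stretches match as read, each with its scatter, so the mean hides no bend that I can see there. The last dusk reading carries its scatter into the flask as 2.1 points.

4. My bet is that this rate holds for the smaller charge, which a single run cannot show. Then the flask loses the fraction 42.0% by 40 min. That is less than the whole charge, so by this reckoning solid stands and the flask is still moving.

5. The forecast says it is still moving, with conversion 41%, target 3%, side product B 17% and intermediate C 21%, on a rate that “does not depend on the amount charged”; its conversion lies just under mine.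

6. The flask gives this: it is still moving, with conversion 43.7%, target 3.59%, side product B 18.1% and intermediate C 15.4%. Starting material stands at 1.04% at 4.00 min and 1.08% at 40.0 min. The flask's mean rate of conversion is 0.0164 M/min against my 0.0157 M/min, a gap of 1.7 points, inside 2.1 points.

    starting material ⇌ intermediate A (K = 1.94, k = 0.836 /min)
    starting material → intermediate B (k = 0.485 /min)
    intermediate A → side product A (k = 0.111 /min)
    intermediate A → intermediate C (k = 0.670 /min)
    intermediate B → side product B (k = 0.236 /min)
    intermediate C → target (k = 0.0114 /min)
    solid substrate ⇌ starting material, rate k7*(cs7 - [starting material]) while solid is left; crystals form when [starting material] > cs7 (solubility = 0.140 M, k = 0.135 /min)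
    2 starting material → self-condensation product (k = 0.334 /M/min)

7. With 0.38 M charged, the supply rate asks for 165% of the charge, and I reckon the charge gone at about 24.2 min. That neighbour flask gives conversion >99.9% at 40 min, with 0% of its solid substrate left, solid or dissolved.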